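Two questions stood on this flask: when Q peaks within 30 min, and how much Q stands then.

in all of them: D 0.050 M (fed, over 10 min)

| flask | Z | L | remark | time |
|---|---|---|---|---|
| beta | 0.80 equiv | 0.0067 M | run made earlier; the fed solution adds 0.20 times the starting volume |  |
| alpha | 0.80 equiv | 0.015 M | run made earlier; the fed solution adds 0.20 times the starting volume |  |
| epsilon | 1.2 equiv | 0.010 M | run made earlier; the fed solution adds 0.20 times the starting volume |  |
| flask | 0.800 equiv | 0.0100 M | the fed solution adds 0.20 times the starting volume | 30 min |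

| run | time / min | Q / % | E / % |
|---|---|---|---|
| beta | 2.50 | 3.9 | 1.4 |
| beta | 5.00 | 11.2 | 3.7 |
| beta | 8.00 | 20.3 | 5.4 |
| beta | 15.0 | 22.1 | 5.7 |
| beta | 25.0 | 21.8 | 5.5 |
| alpha | 2.50 | 5.7 | 1.4 |
| alpha | 5.00 | 11.2 | 2.5 |
| alpha | 8.00 | 16.8 | 6.4 |
| alpha | 15.0 | 21.8 | 6.8 |
| alpha | 25.0 | 18.7 | 6.9 |
| epsilon | 2.50 | 5.4 | 2.7 |
| epsilon | 5.00 | 11.9 | 5.7 |
| epsilon | 8.00 | 17.1 | 7.9 |
| epsilon | 15.0 | 21.2 | 9.5 |
| epsilon | 25.0 | 19.9 | 7.0 |

(each reading ± 1 percentage point)

* the best time, 30 min at the latest, for Q
* the amount of Q, in percent of the D charged, at that time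

- every charge counts on the volume at the start, and the solution that is fed holds the whole dose
- the analysis behind the earlier runs scatters by 1 percentage point, standard deviation
- percentages count the whole charge, also what has not yet gone in

I reckoned with one number, the Q share: the part of the D fed so far, less E, that stands as Q. Pooling the readings of the earlier runs at 8.00 min gave 0.246, about a quarter, where an even split would stand at 0.5. A constant share makes Q grow with what has gone in, so I put the maximum in this flask at the end of the feed, 10 min. The two runs with 0.80 equiv of Z held a mean E of 6.25% at 15.0 min, so the share of the remainder gave 23.1% of Q.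

The forecast gave 22% at 13 min, “a broad maximum shortly after feed end”.

The simulation of this flask gave 23.0% at 10.6 min.

    D + L → G (k = 2.40 M⁻¹ min⁻¹)
    Z + Q ⇌ E (K = 9.50 M⁻¹, k = 76.0 M⁻¹ min⁻¹)
    D ⇌ Q (K = 0.360, k = 1.30 min⁻¹)

In this flask D and Q, by that step alone, relax into each other with a half-life of 0.141 min, much shorter than 30 min: a fast pre-equilibrium. At the best time the Q share of this flask stood at 0.246. The neighbouring reading of this flask at 12.0 min held 6.62% of E; with that E, the share gives 23.0%, and Q stood at 22.8%.

(The data come from a simulation on assumed constants, and the scatter is random.)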